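The trans-decalin is opened at C1–C10 (ring A) and C8–C9 (ring B), which unfolds it into an acyclic aldehyde–enone whose only core stereocentre is C5. One radical chain then rebuilds both rings: the C8 acyl radical closes ring B on the C9=C10 olefin, and the tertiary C10 radical so formed, already carrying the angular methyl C20, closes ring A by attacking C1 of a vinyl ketone. The step exploits the quaternary ring-fusion carbon C10 lying between the oxygenated C8 and the gem-dimethyl C4. C5 is set by Ireland–Claisen chirality transfer from a CBS-derived carbinol, C9 and C10 are relayed from it, and C13 is bought as (S)-citronellol.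

Key step: step 9

Remark: carbon numbers are those of the labdane skeleton (C1–C10 decalin, C11–C16 side chain with C16 the methyl on C13, C17 on C8, C18/C19 on C4, C20 on C10); the target is the normal-series isomer with 5α-H, 9α-H, 10β-methyl, 8α-OH and 13S.

Step 1
Reactants: 1 (S)-citronellol
Product: 2 (S)-citronellyl pivalate
Conditions: pivaloyl chloride, pyridine, DMAP (cat.), CH2Cl2, 0 °C
Reagents that add atoms: pivaloyl chloride CC(C)(C)C(Cl)=O
Why: Esterification of the primary alcohol gives a non-enolisable ester that should survive the later enolate, organometallic and radical steps and is cleaved by the alkali of step 11.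

Step 2
Reactants: 2 (S)-citronellyl pivalate
Product: 3 (4S)-4-methyl-6-(pivaloyloxy)hexanoic acid
Conditions: RuCl3·xH2O (2 mol %), NaIO4, CCl4/MeCN/H2O, 25 °C
Reagents that add atoms: sodium periodate [Na+].[O-]I(=O)(=O)=O; water O
Why: Ruthenium tetroxide-catalysed oxidative cleavage of the trisubstituted olefin gives the carboxylic acid whose carbon becomes C9, leaving the ester and the C13 stereocentre untouched.

Step 3
Reactants: 4 3-bromo-1,1-dimethoxypropane
Product: 5 6,6-dimethoxyhex-2-yne
Conditions: 1-propynyllithium, THF/DMPU, -20 → 25 °C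
Reagents that add atoms: 1-propynyllithium [Li]C#CC
Why: SN2 alkylation of the acetylide by the primary bromide gives the 2-alkyne that supplies C20, C10 and C5–C8, with C8 masked as a dimethyl acetal.

Step 4
Reactants: 5 6,6-dimethoxyhex-2-yne; 3 (4S)-4-methyl-6-(pivaloyloxy)hexanoic acid
Product: 8 (3S,7E)-11,11-dimethoxy-3,7-dimethyl-6-oxoundec-7-en-1-yl pivalate, via alkenylzirconocene 6 (not isolated), via acid chloride 7 (not isolated)
Conditions: 5: Cp2Zr(H)Cl, THF, 40 °C; 3: (COCl)2, DMF (cat.), CH2Cl2, then evaporation; both combined with CuBr·SMe2 (10 mol %), THF, 25 °C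
Reagents that add atoms: none
Why: syn-Hydrozirconation should place zirconium on the methyl-bearing, less hindered alkyne carbon after equilibration, and copper-catalysed acylation of the alkenylzirconocene with retention then gives the (E)-α-methyl enone (hydrozirconation–acylation).

Step 5
Reactants: 8 (3S,7E)-11,11-dimethoxy-3,7-dimethyl-6-oxoundec-7-en-1-yl pivalate
Product: 9 (3S,6S,7E)-6-hydroxy-11,11-dimethoxy-3,7-dimethylundec-7-en-1-yl pivalate
Conditions: (R)-2-methyl-CBS-oxazaborolidine (10 mol %), BH3·SMe2, THF, -30 °C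
Reagents that add atoms: none
Why: CBS reduction with the α-methylalkenyl group as the large substituent should deliver hydride to one carbonyl face under catalyst control and set the (6S)-carbinol (the future C9) independently of the remote C13 centre.

Step 6
Reactants: 9 (3S,6S,7E)-6-hydroxy-11,11-dimethoxy-3,7-dimethylundec-7-en-1-yl pivalate
Product: 10 (3S,6S,7E)-6-(isobutyryloxy)-11,11-dimethoxy-3,7-dimethylundec-7-en-1-yl pivalate
Conditions: isobutyryl chloride, pyridine, DMAP (cat.), CH2Cl2, 0 → 25 °C
Reagents that add atoms: isobutyryl chloride CC(C)C(Cl)=O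
Why: Esterification of the secondary allylic alcohol installs the isobutyrate that supplies C3, C4, C18 and C19.

Step 7
Reactants: 10 (3S,6S,7E)-6-(isobutyryloxy)-11,11-dimethoxy-3,7-dimethylundec-7-en-1-yl pivalate
Product: 13 (3R,4E,8S)-2,2,4,8-tetramethyl-3-(3-oxopropyl)-10-(pivaloyloxy)dec-4-enoic acid, via silyl ketene acetal 11 (not isolated), via trimethylsilyl ester 12 (not isolated)
Conditions: LiN(iPr)2, Me3SiCl, THF, -78 → 60 °C; then 1 M HCl, THF, 25 °C
Reagents that add atoms: water O
Why: Ireland–Claisen rearrangement through a chair transition state with the carbinol substituent equatorial should form the C4–C5 bond suprafacially, transferring the carbinol chirality to C5 and giving the (E)-C9=C10 olefin, and the acidic work-up cleaves the silyl ester and the dimethyl acetal.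

Step 8
Reactants: 13 (3R,4E,8S)-2,2,4,8-tetramethyl-3-(3-oxopropyl)-10-(pivaloyloxy)dec-4-enoic acid
Product: 15 (3S,6E,8R)-3,7,9,9-tetramethyl-10-oxo-8-(3-oxopropyl)dodeca-6,11-dien-1-yl pivalate, via acid chloride 14 (not isolated)
Conditions: 1-chloro-N,N,2-trimethylprop-1-en-1-amine, CH2Cl2, 0 → 25 °C; then Bu3SnCH=CH2, Pd(PPh3)4 (5 mol %), THF, 50 °C
Reagents that add atoms: tributyl(vinyl)stannane C=C[Sn](CCCC)(CCCC)CCCC
Why: The chloroenamine converts the hindered acid into its chloride under neutral conditions that spare the aldehyde, and Stille acylation with the vinylstannane gives the vinyl ketone (C1=C2–C3=O).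

Step 9
Reactants: 15 (3S,6E,8R)-3,7,9,9-tetramethyl-10-oxo-8-(3-oxopropyl)dodeca-6,11-dien-1-yl pivalate
Product: 17 (13S)-3,8-dioxo-17-norlabdan-15-yl pivalate, via kinetic C9-epimeric dione 16 (not isolated)
Conditions: t-C12H25SH (0.3 equiv), AIBN (0.2 equiv, in portions), PhCl (0.01 M), 85 °C; then DBU (0.2 equiv), 25 °C
Reagents that add atoms: none
Why: The thiyl radical abstracts the aldehyde hydrogen of 15, the C8 acyl radical adds 6-endo-trig to C9 of the trisubstituted olefin (the C20 methyl on the proximal carbon C10 disfavours 5-exo closure), and the tertiary C10 radical then adds 6-endo-trig to C1 of the vinyl ketone, the α-keto radical at C2 being quenched by the thiol. The closest known reaction types are the acyl radical polyene cascade cyclisation and the thiol-catalysed radical hydroacylation of alkenals. Ring B thus closes at C8–C9 and ring A at C1–C10, both in the 6-endo-trig mode. C10 is controlled by C5: the ring B radical should react through the chair that keeps the bulky C4 chain on C5 equatorial, the in-plane C20 methyl tips axial, and C1 bonds on the equatorial face, so the fusion should be trans. C9 is formed under kinetic control but lies α to the C8 ketone, and DBU should equilibrate it to the equatorial side chain (9α-H). The step needs both cyclisations to outrun hydrogen transfer and intermolecular addition, which high dilution and a sub-stoichiometric thiol should secure.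

Step 10
Reactants: 17 (13S)-3,8-dioxo-17-norlabdan-15-yl pivalate
Product: 18 (13S)-3-oxolabd-8(17)-en-15-yl pivalate
Conditions: Ph3PCH3Br (1.3 equiv), KOtBu (1.2 equiv), THF, 0 → 25 °C
Reagents that add atoms: methyltriphenylphosphonium bromide C[P+](c1ccccc1)(c1ccccc1)c1ccccc1.[Br-]
Why: Wittig methylenation should take place at the C8 ketone, which is less hindered than the C3 ketone flanked by the gem-dimethyl C4, while the basic medium keeps C9 in its equatorial configuration.

Step 11
Reactants: 18 (13S)-3-oxolabd-8(17)-en-15-yl pivalate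
Product: 20 (13S)-labd-8(17)-en-15-ol, via hydrazone 19 (not isolated)
Conditions: N2H4·H2O, KOH, diethylene glycol, 130 °C then 200 °C
Reagents that add atoms: none
Why: Wolff–Kishner reduction (Huang–Minlon conditions) removes the C3 carbonyl through its hydrazone and the hot alkali cleaves the pivalate, no stereocentre being α to a carbonyl at this stage.

Step 12
Reactants: 20 (13S)-labd-8(17)-en-15-ol
Product: 22 (13S)-labdane-8α,15-diol, via organomercurial 21 (not isolated)
Conditions: Hg(OAc)2, THF/H2O, 25 °C; then aq. NaOH, NaBH4, 0 °C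
Reagents that add atoms: water O
Why: Markovnikov oxymercuration–demercuration should deliver water to C8 from the equatorial α-face, because the axial β-trajectory is blocked by the syn-axial C20 methyl, giving the 8α-hydroxyl and the axial C17 methyl.

Step 13
Reactants: 22 (13S)-labdane-8α,15-diol; 23 3-phenylpropanoyl chloride
Product: 24 (13S)-8α-hydroxylabdan-15-yl 3-phenylpropanoate (target)
Conditions: pyridine, DMAP (cat.), CH2Cl2, 0 °C
Reagents that add atoms: none
Why: Esterification should be selective for the primary C15 hydroxyl over the hindered tertiary C8 hydroxyl.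

Compound list
1 | (S)-citronellol, (3S)-3,7-dimethyloct-6-en-1-ol | C[C@H](CCO)CCC=C(C)C | starting material
2 | (S)-citronellyl pivalate | C[C@H](CCOC(=O)C(C)(C)C)CCC=C(C)C | intermediate
3 | (4S)-4-methyl-6-(pivaloyloxy)hexanoic acid | C[C@H](CCOC(=O)C(C)(C)C)CCC(=O)O | intermediate
4 | 3-bromo-1,1-dimethoxypropane | COC(CCBr)OC | starting material
5 | 6,6-dimethoxyhex-2-yne | CC#CCCC(OC)OC | intermediate
6 | chloro[(2E)-6,6-dimethoxyhex-2-en-2-yl]zirconocene | C/C(=C\CCC(OC)OC)[Zr](Cl)(C1C=CC=C1)C1C=CC=C1 | intermediate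
7 | (3S)-6-chloro-3-methyl-6-oxohexyl pivalate (acid chloride of 3) | C[C@H](CCOC(=O)C(C)(C)C)CCC(Cl)=O | intermediate
8 | (3S,7E)-11,11-dimethoxy-3,7-dimethyl-6-oxoundec-7-en-1-yl pivalate | COC(OC)CC/C=C(\C)C(=O)CC[C@H](C)CCOC(=O)C(C)(C)C | intermediate
9 | (3S,6S,7E)-6-hydroxy-11,11-dimethoxy-3,7-dimethylundec-7-en-1-yl pivalate | COC(OC)CC/C=C(C)/[C@@H](O)CC[C@H](C)CCOC(=O)C(C)(C)C | intermediate
10 | (3S,6S,7E)-6-(isobutyryloxy)-11,11-dimethoxy-3,7-dimethylundec-7-en-1-yl pivalate | COC(OC)CC/C=C(C)/[C@@H](OC(=O)C(C)C)CC[C@H](C)CCOC(=O)C(C)(C)C | intermediate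
11 | trimethylsilyl ketene acetal of 10 | COC(OC)CC/C=C(C)/[C@@H](OC(O[Si](C)(C)C)=C(C)C)CC[C@H](C)CCOC(=O)C(C)(C)C | intermediate
12 | trimethylsilyl (3R,4E,8S)-3-(3,3-dimethoxypropyl)-2,2,4,8-tetramethyl-10-(pivaloyloxy)dec-4-enoate | C[Si](C)(C)OC(=O)C(C)(C)[C@@H](/C(C)=C/CC[C@H](C)CCOC(=O)C(C)(C)C)CCC(OC)OC | intermediate
13 | (3R,4E,8S)-2,2,4,8-tetramethyl-3-(3-oxopropyl)-10-(pivaloyloxy)dec-4-enoic acid | OC(=O)C(C)(C)[C@@H](/C(C)=C/CC[C@H](C)CCOC(=O)C(C)(C)C)CCC=O | intermediate
14 | acid chloride of 13 | ClC(=O)C(C)(C)[C@@H](/C(C)=C/CC[C@H](C)CCOC(=O)C(C)(C)C)CCC=O | intermediate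
15 | (3S,6E,8R)-3,7,9,9-tetramethyl-10-oxo-8-(3-oxopropyl)dodeca-6,11-dien-1-yl pivalate | C=CC(=O)C(C)(C)[C@@H](/C(C)=C/CC[C@H](C)CCOC(=O)C(C)(C)C)CCC=O | intermediate
16 | (13S)-3,8-dioxo-17-norlabdan-15-yl pivalate as the kinetic mixture of C9 epimers (5α-H, 10β-methyl) | C[C@H](CCOC(=O)C(C)(C)C)CCC1[C@@]2(C)CCC(=O)C(C)(C)[C@@H]2CCC1=O | intermediate
17 | (13S)-3,8-dioxo-17-norlabdan-15-yl pivalate (5α-H, 9α-H, 10β-methyl) | C[C@H](CCOC(=O)C(C)(C)C)CC[C@@H]1[C@@]2(C)CCC(=O)C(C)(C)[C@@H]2CCC1=O | intermediate
18 | (13S)-3-oxolabd-8(17)-en-15-yl pivalate | C[C@H](CCOC(=O)C(C)(C)C)CC[C@@H]1[C@@]2(C)CCC(=O)C(C)(C)[C@@H]2CCC1=C | intermediate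
19 | 3-hydrazone of 18 | C[C@H](CCOC(=O)C(C)(C)C)CC[C@@H]1[C@@]2(C)CCC(=NN)C(C)(C)[C@@H]2CCC1=C | intermediate
20 | (13S)-labd-8(17)-en-15-ol | C[C@H](CCO)CC[C@@H]1[C@@]2(C)CCCC(C)(C)[C@@H]2CCC1=C | intermediate
21 | (13S)-17-(acetoxymercurio)labdane-8α,15-diol | C[C@H](CCO)CC[C@@H]1[C@@]2(C)CCCC(C)(C)[C@@H]2CC[C@@]1(C[Hg]OC(C)=O)O | intermediate
22 | (13S)-labdane-8α,15-diol | C[C@H](CCO)CC[C@@H]1[C@@]2(C)CCCC(C)(C)[C@@H]2CC[C@@]1(C)O | intermediate
23 | 3-phenylpropanoyl chloride | O=C(Cl)CCc1ccccc1 | starting material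
24 | (13S)-8α-hydroxylabdan-15-yl 3-phenylpropanoate, (5S,8R,9R,10S,13S) | C[C@H](CCOC(=O)CCc1ccccc1)CC[C@@H]1[C@@]2(C)CCCC(C)(C)[C@@H]2CC[C@@]1(C)O | target

Total step count: 13. Longest linear sequence: 12 steps (steps 1, 2 and 4–13); step 3 makes the second fragment, which joins at step 4.

Steps most likely to fail

Step 9 (key step). Hydrogen transfer to the acyl or the C10 radical may outrun cyclisation, the acyl radical may lose carbon monoxide, or ring A may close through the cis-fused transition state. The fallback sets out from 15 and comes back at 17, forming the two rings one at a time with known chemistry. Me2AlCl (CH2Cl2, -78 °C) should close ring B by an intramolecular carbonyl-ene reaction (C8–C9 bond, hydrogen taken from C20) to give the methylenecyclohexanol F1, in which the C5 chain and ring conformation are fixed before ring A is made. Fe(acac)3 and PhSiH3 (EtOH, 60 °C) should then deliver a hydrogen atom to the exocyclic methylene, and the tertiary C10 radical should close ring A at C1–C10 on the vinyl ketone (hydrogen-atom-transfer Giese cyclisation) to give the hydroxy ketone F2. Dess–Martin oxidation of the C8 carbinol followed by DBU gives 17.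

Step 10. Chemoselectivity may be lost, with methylenation also at the C3 ketone or enolisation without olefination. The fallback sets out from 17 and comes back at 20, separating the two carbonyl groups by thermodynamic rather than kinetic discrimination. Ethane-1,2-diol and TsOH (benzene, water removal) should ketalise only the C8 carbonyl, the C3 carbonyl next to the gem-dimethyl carbon resisting ketal formation, to give the C8 dioxolane F3. Wolff–Kishner reduction then removes the C3 carbonyl and the pivalate to give the ketal alcohol F4. Aqueous HCl in acetone unmasks the ketone to give the hydroxy ketone F5, and excess Ph3P=CH2 gives 20.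

Step 8. The hindered acyl–palladium intermediate may decarbonylate, or the free aldehyde and the vinyl ketone may condense or polymerise under the coupling conditions. The fallback sets out from 10 and comes back at 15, keeping the aldehyde masked until the vinyl ketone is in place. The Ireland–Claisen rearrangement is worked up at pH 5 so that the dimethyl acetal survives, giving the acetal acid F6. The chloroenamine followed by MeNHOMe·HCl and pyridine gives the N-methoxy-N-methylamide F7, and CH2=CHMgBr (THF, -20 °C) gives the vinyl ketone acetal F8. Amberlyst-15 in wet acetone then unveils the aldehyde to give 15.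

Further compounds
F1 | step 9 | (3S)-5-[(3R)-6-hydroxy-2-methylene-3-(2-methyl-3-oxopent-4-en-2-yl)cyclohexyl]-3-methylpentyl pivalate (C8/C9 epimers) | C=CC(=O)C(C)(C)[C@@H]1CCC(O)C(CC[C@H](C)CCOC(=O)C(C)(C)C)C1=C
F2 | step 9 | (13S)-8-hydroxy-3-oxo-17-norlabdan-15-yl pivalate (C8/C9 epimers) | C[C@H](CCOC(=O)C(C)(C)C)CCC1[C@@]2(C)CCC(=O)C(C)(C)[C@@H]2CCC1O
F3 | step 10 | (13S)-8,8-(ethylenedioxy)-3-oxo-17-norlabdan-15-yl pivalate | C[C@H](CCOC(=O)C(C)(C)C)CC[C@@H]1[C@@]2(C)CCC(=O)C(C)(C)[C@@H]2CCC13OCCO3
F4 | step 10 | (13S)-8,8-(ethylenedioxy)-17-norlabdan-15-ol | C[C@H](CCO)CC[C@@H]1[C@@]2(C)CCCC(C)(C)[C@@H]2CCC13OCCO3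
F5 | step 10 | (13S)-15-hydroxy-17-norlabdan-8-one | C[C@H](CCO)CC[C@@H]1[C@@]2(C)CCCC(C)(C)[C@@H]2CCC1=O
F6 | step 8 | (3R,4E,8S)-3-(3,3-dimethoxypropyl)-2,2,4,8-tetramethyl-10-(pivaloyloxy)dec-4-enoic acid | OC(=O)C(C)(C)[C@@H](/C(C)=C/CC[C@H](C)CCOC(=O)C(C)(C)C)CCC(OC)OC
F7 | step 8 | N-methoxy-N-methylamide of F6 | CON(C)C(=O)C(C)(C)[C@@H](/C(C)=C/CC[C@H](C)CCOC(=O)C(C)(C)C)CCC(OC)OC
F8 | step 8 | (3S,6E,8R)-8-(3,3-dimethoxypropyl)-3,7,9,9-tetramethyl-10-oxododeca-6,11-dien-1-yl pivalate | C=CC(=O)C(C)(C)[C@@H](/C(C)=C/CC[C@H](C)CCOC(=O)C(C)(C)C)CCC(OC)OC
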